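**Plan**

Target numbering: C1 (=CHBr), C2 (CCl), C3 and C4 (oxirane carbons), C5 (CH2), C6 (CHOH), C7 (CBr), C8 (CH2Cl).
Retrosynthesis: the oxirane C3–O–C4 is opened to the (E)-C3=C4 alkene; Br and Cl are taken off C7/C8 (isopropenyl group); the (Z)-BrCH=CCl unit is traced to a C2 aldehyde plus one carbon (bromoalkyne); last, the C5–C6 bond is cut by a vinylogous aldol.
Enabling feature: the C6 carbinol, the C5 methylene and the C4=C3(CH3) alkene ending in C2 at carbonyl level form a δ-hydroxy-α-methyl enal pattern, and C7, C8 and the C7 methyl are a masked isopropenyl group. The chain is therefore tiglic aldehyde plus methacrolein.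
Forward: the chain is joined first (C5–C6), C1 is added and the alkyne is turned into the Z-bromochloroalkene, C7/C8 are bromochlorinated, and the only ring, the oxirane, is closed last.
Stereochemistry: C6 from the chiral boron Lewis acid of the aldol, C7 from the chiral titanium catalyst, C3/C4 from the C6–OH-directed epoxidation of the E alkene made in the aldol, and the Z dihalide from anti-hydrochlorination.

Key step: step 2

Assumption: the N-tosyl-(S)-tryptophan-derived B-phenyl oxazaborolidinone is taken to expose the Re face of bound methacrolein (indole-stacking model), and the Schiff-base ligand enantiomer in step 7 is the one that sends bromine to the Si face of C2 of 9; if either sense proves opposite, the enantiomeric catalyst is used with no other change.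

**Route**

Step 1
Reactants: 1 (2E)-2-methylbut-2-enal (tiglic aldehyde)
Product: 2 tert-butyl(dimethyl){[(1E)-2-methylbuta-1,3-dien-1-yl]oxy}silane
Conditions: TBSOTf, Et3N, Et2O, 0 °C to rt
Reagents that add atoms: tert-butyldimethylsilyl triflate, CC(C)(C)[Si](C)(C)OS(=O)(=O)C(F)(F)F
Why: Soft enolization (O-silylation of the enal, then γ-deprotonation by the amine) should give the linear silyl dienol ether; no stereocenter is formed and a minor 1Z isomer would lead to the same aldol product.

Step 2
Reactants: 2 tert-butyl(dimethyl){[(1E)-2-methylbuta-1,3-dien-1-yl]oxy}silane; 3 2-methylprop-2-enal (methacrolein)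
Product: 4 (2E,5R)-5-hydroxy-2,6-dimethylhepta-2,6-dienal
Conditions: N-tosyl-(S)-tryptophan-derived B-phenyl oxazaborolidinone (50 mol %), i-PrOH, EtCN, −78 °C
Reagents that add atoms: none
Why: Vinylogous Mukaiyama aldol: the boron of the oxazaborolidinone binds methacrolein, and the terminal (γ) carbon of dienol ether 2 attacks the carbonyl carbon through an open, antiperiplanar transition state, the silyl group being passed to i-PrOH. The closest known reaction type is the enantioselective vinylogous Mukaiyama aldol of aldehyde-derived silyl dienol ethers under tryptophan-based oxazaborolidinone promotion. No ring is closed. The new C6 stereocenter (C5 of 4) is set by the catalyst, whose indole ring stacks over one face of the bound aldehyde so that attack comes from the Re face and gives (R). The new C2=C3 alkene of 4 should be E because the enal re-forms in its conjugated, less strained geometry. The step needs γ- over α-attack and 1,2- over 1,4-addition: the C2 methyl and the O-silyl group of 2 flank the α-carbon, and the α-methyl group of methacrolein slows conjugate addition.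

Step 3
Reactants: 4 (2E,5R)-5-hydroxy-2,6-dimethylhepta-2,6-dienal
Product: 5 (2E,5R)-5-{[tert-butyl(dimethyl)silyl]oxy}-2,6-dimethylhepta-2,6-dienal
Conditions: TBSCl, imidazole, DMF, rt
Reagents that add atoms: tert-butyldimethylsilyl chloride, CC(C)(C)[Si](C)(C)Cl
Why: Standard silylation of a secondary alcohol; it blocks alkoxide-triggered vinylogous retro-aldol cleavage in the basic step 4 and leaves C5 untouched.

Step 4
Reactants: 5 (2E,5R)-5-{[tert-butyl(dimethyl)silyl]oxy}-2,6-dimethylhepta-2,6-dienal
Product: 7 {[(3R,5E)-8-bromo-2,6-dimethylocta-1,5-dien-7-yn-3-yl]oxy}(tert-butyl)dimethylsilane, via dibromoalkene 6 (not isolated)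
Conditions: Ph3P(CHBr2)Br, t-BuOK, THF, 0 °C to rt; then t-BuOK, −78 °C to rt
Reagents that add atoms: (dibromomethyl)triphenylphosphonium bromide, BrC(Br)[P+](c1ccccc1)(c1ccccc1)c1ccccc1.[Br-]
Why: Wittig-type dibromo-olefination (Corey–Fuchs ylide) followed in the same flask by anti E2 loss of HBr from the 1,1-dibromoalkene should give the 1-bromoalkyne; the 5E alkene and C3 are not involved.

Step 5
Reactants: 7 {[(3R,5E)-8-bromo-2,6-dimethylocta-1,5-dien-7-yn-3-yl]oxy}(tert-butyl)dimethylsilane
Product: 8 {[(3R,5E,7Z)-8-bromo-7-chloro-2,6-dimethylocta-1,5,7-trien-3-yl]oxy}(tert-butyl)dimethylsilane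
Conditions: LiCl, Pd(OAc)2 (5 mol %), AcOH, rt
Reagents that add atoms: lithium chloride, [Li+].[Cl-]
Why: Palladium-catalysed hydrochlorination of a 1-bromoalkyne: trans-chloropalladation at the carbon remote from bromine and protodepalladation with retention add H and Cl anti, so Cl and Br should end cis (7Z).

Step 6
Reactants: 8 {[(3R,5E,7Z)-8-bromo-7-chloro-2,6-dimethylocta-1,5,7-trien-3-yl]oxy}(tert-butyl)dimethylsilane
Product: 9 (3R,5E,7Z)-8-bromo-7-chloro-2,6-dimethylocta-1,5,7-trien-3-ol
Conditions: HF·pyridine, pyridine, THF, 0 °C to rt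
Reagents that add atoms: none
Why: Fluoride-mediated desilylation under buffered, non-basic conditions, chosen to avoid base-induced loss of HCl from the (Z)-bromochloroalkene; C3 is untouched.

Step 7
Reactants: 9 (3R,5E,7Z)-8-bromo-7-chloro-2,6-dimethylocta-1,5,7-trien-3-ol
Product: 10 (2R,3R,5E,7Z)-2,8-dibromo-1,7-dichloro-2,6-dimethylocta-5,7-dien-3-ol
Conditions: NBS, ClTi(Oi-Pr)3, chiral tridentate Schiff-base ligand (salicylaldimine of a 1,1-diaryl amino alcohol, 20 mol %), hexanes, −20 °C
Reagents that add atoms: N-bromosuccinimide, O=C1CCC(=O)N1Br; chlorotitanium triisopropoxide, CC(C)O[Ti](Cl)(OC(C)C)OC(C)C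
Why: Titanium–Schiff-base-catalysed enantioselective bromochlorination of an allylic alcohol: the C3 alkoxide binds the chiral Ti complex, NBS forms the bromonium ion on the C1=C2 alkene and the Ti-bound chloride is delivered to the terminal carbon C1 anti to bromine, so bromine should end on the tertiary C2 on its Si face ((2R), catalyst control), while the halogenated, non-allylic diene is left alone.

Step 8
Reactants: 10 (2R,3R,5E,7Z)-2,8-dibromo-1,7-dichloro-2,6-dimethylocta-5,7-dien-3-ol
Product: 11 (2R,3R)-3-bromo-1-{(2S,3R)-3-[(Z)-2-bromo-1-chloroethenyl]-3-methyloxiran-2-yl}-4-chloro-3-methylbutan-2-ol (target)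
Conditions: VO(acac)2 (5 mol %), t-BuOOH (decane), CH2Cl2, 0 °C to rt
Reagents that add atoms: tert-butyl hydroperoxide, CC(C)(C)OO
Why: Hydroxyl-directed vanadium-catalysed epoxidation of a homoallylic alcohol: oxygen is passed from the vanadate ester of the C3–OH through a chair-like transition state with the bulky C2 substituent equatorial, which should give the 1,3-syn epoxy alcohol, and syn addition to the 5E alkene sets both oxirane centres (2S,3R) at once; the electron-poor dihaloalkene does not react.

**Compound list**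

1 | (2E)-2-methylbut-2-enal (tiglic aldehyde) | C/C=C(\C)C=O | starting material
2 | tert-butyl(dimethyl){[(1E)-2-methylbuta-1,3-dien-1-yl]oxy}silane | CC(C)(C)[Si](C)(C)O/C=C(C)/C=C | intermediate
3 | 2-methylprop-2-enal (methacrolein) | CC(=C)C=O | starting material
4 | (2E,5R)-5-hydroxy-2,6-dimethylhepta-2,6-dienal | O=C/C(C)=C/C[C@@H](O)C(C)=C | intermediate
5 | (2E,5R)-5-{[tert-butyl(dimethyl)silyl]oxy}-2,6-dimethylhepta-2,6-dienal | O=C/C(C)=C/C[C@@H](O[Si](C)(C)C(C)(C)C)C(C)=C | intermediate
6 | tert-butyl{[(3R,5E)-8,8-dibromo-2,6-dimethylocta-1,5,7-trien-3-yl]oxy}dimethylsilane | BrC(Br)=C/C(C)=C/C[C@@H](O[Si](C)(C)C(C)(C)C)C(C)=C | intermediate (not isolated)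
7 | {[(3R,5E)-8-bromo-2,6-dimethylocta-1,5-dien-7-yn-3-yl]oxy}(tert-butyl)dimethylsilane | BrC#C/C(C)=C/C[C@@H](O[Si](C)(C)C(C)(C)C)C(C)=C | intermediate
8 | {[(3R,5E,7Z)-8-bromo-7-chloro-2,6-dimethylocta-1,5,7-trien-3-yl]oxy}(tert-butyl)dimethylsilane | Br/C=C(Cl)/C(C)=C/C[C@@H](O[Si](C)(C)C(C)(C)C)C(C)=C | intermediate
9 | (3R,5E,7Z)-8-bromo-7-chloro-2,6-dimethylocta-1,5,7-trien-3-ol | Br/C=C(Cl)/C(C)=C/C[C@@H](O)C(C)=C | intermediate
10 | (2R,3R,5E,7Z)-2,8-dibromo-1,7-dichloro-2,6-dimethylocta-5,7-dien-3-ol | Br/C=C(Cl)/C(C)=C/C[C@@H](O)[C@@](C)(Br)CCl | intermediate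
11 | (2R,3R)-3-bromo-1-{(2S,3R)-3-[(Z)-2-bromo-1-chloroethenyl]-3-methyloxiran-2-yl}-4-chloro-3-methylbutan-2-ol | C[C@](Br)(CCl)[C@H](O)C[C@@H]1O[C@@]1(C)/C(Cl)=C/Br | target

Total step count: 8
Longest linear sequence: 8 steps (1 to 11)

**Steps most likely to fail**

Step 7. The chloride may open the bromonium ion at the tertiary carbon C2 (Markovnikov sense) instead of being delivered to C1, the resident C3 centre may work against the catalyst so that facial selectivity at C2 is poor, or the diene may be brominated in competition. The fallback moves the halogenation to the small fragment; it sets out from 2 and returns at 10. 2-Methylprop-2-en-1-ol, a primary achiral allylic alcohol on which the catalyst alone sets the centre, is bromochlorinated under the conditions of step 7 to (2R)-2-bromo-3-chloro-2-methylpropan-1-ol F1. Dess–Martin oxidation should give (2R)-2-bromo-3-chloro-2-methylpropanal F2, which takes the place of 3 in the aldol of step 2 with 2 and should give (2E,5R,6R)-6-bromo-7-chloro-5-hydroxy-2,6-dimethylhept-2-enal F3. Silylation as in step 3 gives the silyl ether F4; dibromo-olefination gives the dibromoalkene F5, which is not isolated; elimination with NaHMDS at −78 °C, chosen to spare the tertiary bromide, gives the bromoalkyne F6; hydrochlorination as in step 5 gives the (Z)-bromochloroalkene F7; HF·pyridine then gives 10.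

Step 8. The directed oxygen transfer may lose facial selectivity, or the Lewis-acidic vanadium may promote attack of the C3 hydroxyl on the new vinyl oxirane (5-endo opening to a tetrahydrofuran). The fallback replaces substrate direction by reagent control and places the epoxidation before the halogenation; it sets out from 8 and returns at 11. Shi epoxidation of 8 with the L-fructose-derived ketone (Oxone, K2CO3, MeCN/dimethoxymethane/water, 0 °C), in which the trisubstituted alkene reacts ahead of the isopropenyl group, should give tert-butyl{[(2R)-1-{(2S,3R)-3-[(Z)-2-bromo-1-chloroethenyl]-3-methyloxiran-2-yl}-3-methylbut-3-en-2-yl]oxy}dimethylsilane F8. Desilylation with Bu4NF buffered with AcOH gives (2R)-1-{(2S,3R)-3-[(Z)-2-bromo-1-chloroethenyl]-3-methyloxiran-2-yl}-3-methylbut-3-en-2-ol F9, and bromochlorination of F9 under the conditions of step 7 gives 11.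

Step 2. Facial control by the boron Lewis acid may be incomplete with so small an enal, and α-attack of the dienol ether or conjugate addition may compete. The fallback forms the same bond by allylboration and builds the enal afterwards; it sets out from 3 and returns at 5. Brown allylboration of 3 with the enantiomer of B-allyldiisopinocampheylborane that adds to the Re face (expected: the reagent from (−)-α-pinene; Et2O, −78 °C, then NaOH/H2O2) should give (3R)-2-methylhexa-1,5-dien-3-ol F10. Silylation (TBSCl, imidazole) gives tert-butyl(dimethyl){[(3R)-2-methylhexa-1,5-dien-3-yl]oxy}silane F11, and cross-metathesis of F11 with 3 (second-generation Grubbs catalyst, CH2Cl2, 40 °C) should give the E enal 5, the hindered isopropenyl group staying inert.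

**Further compounds**

F1 | step 7 | (2R)-2-bromo-3-chloro-2-methylpropan-1-ol | C[C@](Br)(CCl)CO
F2 | step 7 | (2R)-2-bromo-3-chloro-2-methylpropanal | C[C@](Br)(CCl)C=O
F3 | step 7 | (2E,5R,6R)-6-bromo-7-chloro-5-hydroxy-2,6-dimethylhept-2-enal | O=C/C(C)=C/C[C@@H](O)[C@@](C)(Br)CCl
F4 | step 7 | (2E,5R,6R)-6-bromo-5-{[tert-butyl(dimethyl)silyl]oxy}-7-chloro-2,6-dimethylhept-2-enal | O=C/C(C)=C/C[C@@H](O[Si](C)(C)C(C)(C)C)[C@@](C)(Br)CCl
F5 | step 7 | tert-butyl(dimethyl){[(2R,3R,5E)-2,8,8-tribromo-1-chloro-2,6-dimethylocta-5,7-dien-3-yl]oxy}silane | BrC(Br)=C/C(C)=C/C[C@@H](O[Si](C)(C)C(C)(C)C)[C@@](C)(Br)CCl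
F6 | step 7 | tert-butyl{[(2R,3R,5E)-2,8-dibromo-1-chloro-2,6-dimethyloct-5-en-7-yn-3-yl]oxy}dimethylsilane | BrC#C/C(C)=C/C[C@@H](O[Si](C)(C)C(C)(C)C)[C@@](C)(Br)CCl
F7 | step 7 | tert-butyl{[(2R,3R,5E,7Z)-2,8-dibromo-1,7-dichloro-2,6-dimethylocta-5,7-dien-3-yl]oxy}dimethylsilane | Br/C=C(Cl)/C(C)=C/C[C@@H](O[Si](C)(C)C(C)(C)C)[C@@](C)(Br)CCl
F8 | step 8 | tert-butyl{[(2R)-1-{(2S,3R)-3-[(Z)-2-bromo-1-chloroethenyl]-3-methyloxiran-2-yl}-3-methylbut-3-en-2-yl]oxy}dimethylsilane | C=C(C)[C@H](O[Si](C)(C)C(C)(C)C)C[C@@H]1O[C@@]1(C)/C(Cl)=C/Br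
F9 | step 8 | (2R)-1-{(2S,3R)-3-[(Z)-2-bromo-1-chloroethenyl]-3-methyloxiran-2-yl}-3-methylbut-3-en-2-ol | C=C(C)[C@H](O)C[C@@H]1O[C@@]1(C)/C(Cl)=C/Br
F10 | step 2 | (3R)-2-methylhexa-1,5-dien-3-ol | C=CC[C@@H](O)C(C)=C
F11 | step 2 | tert-butyl(dimethyl){[(3R)-2-methylhexa-1,5-dien-3-yl]oxy}silane | C=CC[C@@H](O[Si](C)(C)C(C)(C)C)C(C)=C
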